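## The problem

Target 14 is a 6,8-linked biflavone. C6 of unit 1 (a 5,7-dihydroxyflavone) is bonded to C8 of unit 2 (a 5-hydroxy-7-methoxyflavone), and each unit carries a 4-methoxyphenyl ring at C2. The two benzopyranones are joined only through this one aryl–aryl bond, which has four ortho substituents: O5 and O7 in unit 1, and the 7-methoxy group and the C8a–O1 bond in unit 2. There is no stereocentre; the hindered axis is the only stereogenic element, nothing else in the molecule could control it, and it is drawn without a descriptor. The real selectivity problems are constitutional. C6 and C8 of a 5,7-dioxygenated flavone are electronically alike, and in a 5-hydroxyflavone they are exchanged when the pyranone opens and recloses through O5 (Wessely–Moser rearrangement), so each linkage position must be fixed by structure and then kept away from hot acid or alkali. Six phenolic oxygens must end as three methyl ethers (both 4-methoxyphenyl groups and O7 of unit 2) and three free hydroxyls (O5 and O7 of unit 1, O5 of unit 2), which rules out an unselective final dealkylation. The pyranone rings do not tolerate carbon nucleophiles or hot hydroxide, and phloroglucinol-type rings with free hydroxyls are easily oxidised or alkylated by aldehydes and oxocarbenium ions. The plan exploits the fact that O5 of unit 1 and ring oxygen O1 of unit 2 both stand on carbons next to the axis (C5 next to C6, C8a next to C8): the chain O5–C5–C6–C8–C8a–O1 needs one CH2 group to become a seven-membered 1,3-dioxepine, and O1 of unit 2 is an ordinary phenol oxygen as long as its pyranone has not been built.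

## Retrosynthesis

**14 to 13.** The free hydroxyls at O7 of unit 1 and O5 of unit 2 are traced back to an O–isopropyl and an O–methyl bond in 13.
- The peri methyl ether of unit 2 is the only methyl ether that a chelating boron halide removes, and a secondary alkyl ether is the only other kind such a reagent cleaves readily. Both therefore fall in one operation while the three methoxy groups of 14 stay.
- A methyl group on O7 of unit 1 could not be told apart from the 7-methoxy group of unit 2. A benzyl group would not survive the Lewis acids used earlier.
- The skeleton is unchanged, but 13 has only one free phenol, the chelated 5-OH.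
- The forward reaction must be selective among five alkyl aryl ethers.

**13 to 12, and 12 to 10 plus 11.** The pyranone of unit 2 is cut at O1–C2 (oxidative cyclisation of chalcone 12) and at C2–C3 (aldol condensation of acetophenone 10 with 4-methoxybenzaldehyde 11).
- In 10 the ketone has a hydroxyl on one side and a methoxy group on the other. Only one ring closure exists, and it makes unit 2 8-linked by necessity.
- Cutting unit 1 instead would reopen the 6-versus-8 question, because its acyl carbon lies between two oxygens of the same kind.
- The precursor loses one ring, nine carbons and the second aryl group.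
- The forward steps must respect the finished pyranone of unit 1.

**10 to 8.** The C4a–C4 bond of unit 2 (aryl–acetyl) is cut.
- In phenol 8 the carbon concerned is the only free position ortho to the hydroxyl. The competing position lies between two methoxy groups and cannot give a chelated ketone.
- Carrying the acetyl group through the coupling instead would deactivate the ring that has to be oxidised.
- The forward reaction must be an ortho-selective C-acetylation that leaves C8 of unit 1 alone.

**8 to 7.** The two phenols flanking the axis are reconnected through one CH2 group, giving the dioxepine 7. This adds a ring in the retrosynthetic sense, but it turns the next cut into an intramolecular event. The forward reaction is the solvolysis of a diaryl formaldehyde acetal in which O5 is activated by the neighbouring carbonyl.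

**7 to 6 (key cut).** The C6–C8 biaryl bond is cut inside the seven-membered ring.
- Cutting it without the bridge would call for a cross-coupling of two tetra-ortho-substituted partners, with separate halogenation and metalation of each.
- With the bridge, both partners are used as C–H compounds and the sites are chosen by reach alone.
- Precursor 6 contains one intact flavone and one symmetric trioxygenated benzene.
- The forward reaction must oxidise that benzene ring selectively and let flavone C6 attack it.

**6 to 3 plus 4 (through 5).** The CH2–O bond to the phenoxy ring is cut.
- The opposite polarity, a chloromethyl ether placed on the ring of 3,5-dimethoxyphenol 4, puts an oxocarbenium precursor and a chlorinating agent on a very nucleophilic arene. Self-alkylation and ring chlorination would be expected.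
- Placing the electrophilic carbon on the electron-poor flavone (chloromethyl ether 5, from the O,S-acetal 3) avoids both problems and saves a step.
- The forward reaction is O-alkylation of an ambident phenoxide.

**3 to 2 to 1.** The O5–CH2 and O7–isopropyl bonds are cut in turn, ending at acacetin 1.
- Compound 1 already contains all of unit 1, including its 4-methoxyphenyl group.
- The order follows acidity: the 7-OH reacts with a weak base, and the chelated 5-OH reacts only after full deprotonation.

## Roads not taken

**Alternative 1:** The cut is the C5–C6 bond of unit 1. With it the whole benzo ring of unit 1 is unravelled to a 3,5-dioxo ester chain hanging from a CH2 group on C8 of a finished unit 2 (dioxo ester A2). In the forward direction a base (an alkoxide or an amidine) must make the benzylic CH2 of A2 attack the ester carbonyl, and enolisation then gives the 2-arylphloroglucinol A1.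
- *Merits.* No aryl–aryl coupling is needed. The crowded axis starts as an unhindered sp3–sp2 bond, and no oxidant meets an electron-rich ring.
- *Weak points.*
  - The benzylic CH2 is the least acidic of the three methylene groups of A2. The two doubly activated ones are deprotonated first, which lowers the electrophilicity of the ester and leaves lactonisation through the C5 enol oxygen as the easier closure.
  - A1 is a symmetric triol on which the pyranone of unit 1 must still be built (acylation, condensation, cyclisation).
  - The acyl group of that sequence will sit between two free hydroxyls. Closure through one gives the 6-linked unit and through the other the 8-linked unit, so the central ambiguity returns unless more protecting-group steps are spent.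
  - A2 itself needs functionalisation of a flavone at C8, homologation and a dianion acylation next to a pyranone.
- *Comparison.* This road is better in avoiding the hindered coupling and the oxidation. The chosen plan sets against it that unit 1 is bought complete as 1, that its linkage position is dictated by the reach of the bridge, and that the one pyranone still to be made has a single possible mode of closure.

**Alternative 2:** The cut removes C4a–C4, C4–C3 and O1–C2 in both units at once. It leads from the fully protected biflavone A3 back to the biaryl bis(iodophenol) A4, two molecules of 4-ethynylanisole A5 and carbon monoxide. In the forward direction PdCl2(PPh3)2 under CO in diethylamine would do four things at each iodide: insert zerovalent palladium into the C–I bond, take up CO, transfer the alkyne to give an ynone, and let the neighbouring phenol close the ring in a 6-endo manner.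
- *Merits.*
  - Both pyranones form in one flask.
  - No hydroxide or strong acid is used, so a Wessely–Moser exchange cannot occur.
  - The unit 1 ring of A4 is symmetric, so its monoiodination poses no regiochemical question.
  - A3 needs only one boron trichloride treatment to reach 14.
  - After the biaryl bond it is clearly shorter than the chosen route (two operations against five).
- *Weak points.*
  - It leaves the hardest bond unsolved. A4 still contains the tetra-ortho-substituted axis between two differently protected phloroglucinol rings, which would have to come from a hindered cross-coupling.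
  - Each iodide is flanked by two oxygen substituents. Insertion of CO is therefore slow, alkynylation without CO and 5-exo closure compete, and every loss counts twice.
  - Iodination of the unit 2 ring faces the same choice (ortho to OH or between two methoxy groups) that the chosen route meets in step 6, but without a chelate to correct it.
- *Comparison.* The chosen plan gives up this elegant endgame. In return it offers a defined answer to the biaryl problem and the use of a ready-made unit 1.

**Alternative 3:** The cut takes out C4a–C5 and C6–C7 of unit 1. The benzo ring is divided into a four-carbon diene held in the pyranopyranone A7 and a two-carbon ynol ether attached to C8 of unit 2 (A8). On heating, A8 would add across C3 and C6 of the 2-pyranone ring of A7, and the bridged lactone would lose CO2 to give the biflavone A6.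
- *Merits.*
  - Two complete halves are joined.
  - The future axis exists from the outset as an unhindered sp–sp2 bond.
  - The polarity is matched: the nucleophilic, aryl-bearing alkyne carbon pairs with the electrophilic C6 of the acyl-substituted pyranone. The 6-linkage is therefore encoded.
  - A6 needs only cleavage of two peri methyl ethers and one isopropyl ether to give 14, and no oxidant is used.
- *Weak points.*
  - A7 is the enol ether of a glutaconic anhydride. It is hydrolytically fragile and has no dependable preparation.
  - Its alkoxy donor at the diene terminus offsets the activation by the acyl group.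
  - The first bond must form between an alkyne carbon bearing a di-ortho-substituted aryl group and a fully substituted diene terminus, which is the worst steric case.
  - Aryl ynol ethers tend to hydrate or oligomerise at the temperatures such cycloadditions need.
  - A8 also costs several steps from an 8-haloflavone.
- *Comparison.* This road is the equal of the chosen plan in regiochemical logic and better in convergence. The chosen plan sets against it stable, easily made intermediates and a key reaction of a known type.

Key step: step 4

Assumption: the target is drawn without an axial descriptor, so the biaryl axis is made in racemic form and no atropselective element is built in.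

## Route

Step 1
Reactants: 1 acacetin (5,7-dihydroxy-2-(4-methoxyphenyl)chromen-4-one)
Product: 2 5-hydroxy-7-isopropoxy-2-(4-methoxyphenyl)chromen-4-one
Conditions: 2-bromopropane, K2CO3, DMF, 60 °C
Reagents that add atoms: 2-bromopropane, CC(C)Br
Why: Williamson ether synthesis; the 7-OH is a vinylogous acid and is ionised by K2CO3, whereas the 5-OH is tied up in a hydrogen bond to C4=O and should stay unalkylated under these conditions.

Step 2
Reactants: 2 5-hydroxy-7-isopropoxy-2-(4-methoxyphenyl)chromen-4-one
Product: 3 7-isopropoxy-2-(4-methoxyphenyl)-5-[(methylsulfanyl)methoxy]chromen-4-one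
Conditions: NaH, ClCH2SMe, NaI (cat.), DMF, 0 °C → rt
Reagents that add atoms: chloromethyl methyl sulfide, CSCCl
Why: Williamson alkylation of the chelated phenol after complete deprotonation with NaH; the α-thio halide, made more reactive by Finkelstein exchange with NaI, is reactive enough for the hindered peri oxygen, and phenol methylthiomethyl ethers are routinely made this way.

Step 3
Reactants: 3 7-isopropoxy-2-(4-methoxyphenyl)-5-[(methylsulfanyl)methoxy]chromen-4-one; 4 3,5-dimethoxyphenol
Product: 6 5-[(3,5-dimethoxyphenoxy)methoxy]-7-isopropoxy-2-(4-methoxyphenyl)chromen-4-one, via chloromethyl ether 5 (not isolated)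
Conditions: SO2Cl2 (1.0 equiv), cyclohexene, CH2Cl2, −78 → 0 °C, concentrate; then added to 4, Cs2CO3, DMF, 0 °C → rt
Reagents that add atoms: sulfuryl chloride, O=S(=O)(Cl)Cl (supplies the chlorine of 5; none of its atoms remain in 6)
Why: Chlorinolysis of an O,S-acetal: sulfur is chlorinated much faster than any arene carbon, the chlorosulfonium ion collapses to the aryl chloromethyl ether 5, and cyclohexene takes up the sulfenyl chloride. Williamson O-alkylation of the caesium phenoxide of 4 in DMF then gives the mixed diaryl formaldehyde acetal. The electrophilic carbon sits on the electron-poor flavone, so neither the chlorinating agent nor a chloromethyl ether shares a molecule with the phloroglucinol-type ring.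

Step 4
Reactants: 6 5-[(3,5-dimethoxyphenoxy)methoxy]-7-isopropoxy-2-(4-methoxyphenyl)chromen-4-one
Product: 7 bridged biaryl: 6-(2-oxy-4,6-dimethoxyphenyl)-7-isopropoxy-2-(4-methoxyphenyl)chromen-4-one in which O5 of the flavone and the 2-oxygen of the aryl group are joined by CH2 (seven-membered dibenzo-1,3-dioxepine)
Conditions: PhI(OCOCF3)2 (1.1 equiv), BF3·OEt2 (2.5 equiv), CH2Cl2 (high dilution), −40 °C
Reagents that add atoms: none
Why: The trivalent iodine reagent, activated by BF3, forms a charge-transfer complex with the most electron-rich arene of 6 (the 1,3,5-trioxygenated phenoxy ring) and removes one electron; flavone C6, which lies between two alkoxy groups and meta to the acyl-bearing C4a, attacks the radical cation at the carbon ortho to the acetal oxygen, and a second one-electron oxidation with loss of two protons restores both arenes. The closest known reaction type is the intramolecular oxidative biaryl coupling of phenol ethers with this reagent pair, which has been carried out across heteroatom tethers, including O–X–O bridges that deliver seven-membered dibenzo rings. The one new ring is the 1,3-dioxepine (O5–C5–C6–aryl C–aryl C–O–CH2); it closes by attack of one trigonal arene carbon on another, formally 7-endo-trig when counted along the C–C bond of the radical cation that carries the bridge oxygen. No stereocentre is formed, and the twisted bridged biaryl is obtained as a racemate. Site selectivity is needed on both rings and is secured by the three-atom bridge, which reaches only carbons ortho to its oxygens: on the flavone this is C6 alone, since the other ortho carbon is the quaternary C4a and C8, C3 and the anisyl ring are out of reach. On the phenoxy ring the two ortho carbons are equivalent by symmetry, and the carbon between the methoxy groups is para to the bridge oxygen. More than two equivalents of BF3·OEt2 are used because the pyranone carbonyl binds one, while low temperature and dilution hold back acetal ionisation and intermolecular coupling. The isopropyl and methyl ethers are inert at −40 °C.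

Step 5
Reactants: 7 bridged biaryl (dibenzo-1,3-dioxepine)
Product: 8 5-hydroxy-6-(2-hydroxy-4,6-dimethoxyphenyl)-7-isopropoxy-2-(4-methoxyphenyl)chromen-4-one
Conditions: conc. HCl, MeOH–THF, 60 °C
Reagents that add atoms: none
Why: Acid-catalysed transacetalisation of a formaldehyde acetal; a proton held between C4=O and O5 turns the flavone 5-oxygen into a good leaving group, as in the easy cleavage of 5-O-alkoxymethyl flavones. The large excess of methanol carries the one-carbon unit off as a volatile acetal before it can alkylate the electron-rich ring. Aryl methyl and isopropyl ethers and the pyranone are stable to dilute HCl at this temperature.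

Step 6
Reactants: 8 5-hydroxy-6-(2-hydroxy-4,6-dimethoxyphenyl)-7-isopropoxy-2-(4-methoxyphenyl)chromen-4-one
Product: 10 6-(3-acetyl-2-hydroxy-4,6-dimethoxyphenyl)-5-hydroxy-7-isopropoxy-2-(4-methoxyphenyl)chromen-4-one, via aryl acetate 9 (not isolated)
Conditions: Ac2O, BF3·OEt2, 60 °C; then MeOH–H2O, reflux
Reagents that add atoms: acetic anhydride, CC(=O)OC(C)=O
Why: O-acetylation followed by Fries rearrangement (overall a Friedel–Crafts acetylation), the standard entry to 2-hydroxy-4,6-dimethoxyacetophenones. The acetyl group settles on the only free carbon ortho to the phenol because it is held there in a six-membered chelate, whereas acylation between the two methoxy groups is hindered and reversible. Binding of boron to the C4=O/5-OH pair deactivates C8 of unit 1, and the aqueous methanol treatment frees the boron-bound oxygens.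

Step 7
Reactants: 10 6-(3-acetyl-2-hydroxy-4,6-dimethoxyphenyl)-5-hydroxy-7-isopropoxy-2-(4-methoxyphenyl)chromen-4-one; 11 4-methoxybenzaldehyde
Product: 12 (E)-chalcone: 5-hydroxy-6-{2-hydroxy-4,6-dimethoxy-3-[(E)-3-(4-methoxyphenyl)prop-2-enoyl]phenyl}-7-isopropoxy-2-(4-methoxyphenyl)chromen-4-one
Conditions: KOH (50% aq.), EtOH, 0 °C → rt; then dil. HCl
Reagents that add atoms: none
Why: Claisen–Schmidt condensation, well established for 2-hydroxy-4,6-dimethoxyacetophenones with this aldehyde; E1cB dehydration gives the conjugated E alkene. The 5-OH of unit 1 is ionised first, which lowers the electrophilicity of its C2, so the existing pyranone should withstand hydroxide at room temperature.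

Step 8
Reactants: 12 (E)-chalcone
Product: 13 5-hydroxy-7-isopropoxy-2-(4-methoxyphenyl)-6-[5,7-dimethoxy-2-(4-methoxyphenyl)-4-oxochromen-8-yl]chromen-4-one
Conditions: I2 (10 mol %), DMSO, 120 °C
Reagents that add atoms: none
Why: Iodine-catalysed oxidative cyclisation of a 2'-hydroxychalcone: 6-endo oxa-Michael closure through the only phenol ortho to the ketone, then iodination–elimination, with DMSO re-oxidising HI. The other ortho position carries a methoxy group, so the new flavone can only be 8-linked. Iodine is kept catalytic to avoid ring iodination at C8 of unit 1.

Step 9
Reactants: 13 5-hydroxy-7-isopropoxy-2-(4-methoxyphenyl)-6-[5,7-dimethoxy-2-(4-methoxyphenyl)-4-oxochromen-8-yl]chromen-4-one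
Product: 14 target biflavone: 5,7-dihydroxy-6-[5-hydroxy-7-methoxy-2-(4-methoxyphenyl)-4-oxochromen-8-yl]-2-(4-methoxyphenyl)chromen-4-one
Conditions: BCl3 (excess, 1 M in CH2Cl2), CH2Cl2, −78 °C → rt; then MeOH, aq. HCl
Reagents that add atoms: none
Why: Lewis-acid ether cleavage with two known selectivities of BCl3: aryl isopropyl ethers are cleaved through the secondary alkyl group, and a methyl ether peri to a carbonyl is cleaved through a six-membered boron chelate. Unchelated aryl methyl ethers (O7 of unit 2 and both anisyl groups) are left alone. No new stereo element arises, and the conditions do not open either pyranone.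

## Compound list

1 | acacetin, 5,7-dihydroxy-2-(4-methoxyphenyl)chromen-4-one | COc1ccc(cc1)-c1cc(=O)c2c(O)cc(O)cc2o1 | starting material
2 | 5-hydroxy-7-isopropoxy-2-(4-methoxyphenyl)chromen-4-one | COc1ccc(cc1)-c1cc(=O)c2c(O)cc(OC(C)C)cc2o1 | intermediate
3 | 7-isopropoxy-2-(4-methoxyphenyl)-5-[(methylsulfanyl)methoxy]chromen-4-one | COc1ccc(cc1)-c1cc(=O)c2c(OCSC)cc(OC(C)C)cc2o1 | intermediate
4 | 3,5-dimethoxyphenol | COc1cc(O)cc(OC)c1 | starting material
5 | 5-(chloromethoxy)-7-isopropoxy-2-(4-methoxyphenyl)chromen-4-one (not isolated) | COc1ccc(cc1)-c1cc(=O)c2c(OCCl)cc(OC(C)C)cc2o1 | intermediate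
6 | 5-[(3,5-dimethoxyphenoxy)methoxy]-7-isopropoxy-2-(4-methoxyphenyl)chromen-4-one | COc1ccc(cc1)-c1cc(=O)c2c(OCOc3cc(OC)cc(OC)c3)cc(OC(C)C)cc2o1 | intermediate
7 | methylene-bridged 6-(2-oxy-4,6-dimethoxyphenyl)-7-isopropoxy-2-(4-methoxyphenyl)chromen-4-one (dibenzo-1,3-dioxepine, racemic) | COc1ccc(cc1)-c1cc(=O)c2c3OCOc4cc(OC)cc(OC)c4-c3c(OC(C)C)cc2o1 | intermediate
8 | 5-hydroxy-6-(2-hydroxy-4,6-dimethoxyphenyl)-7-isopropoxy-2-(4-methoxyphenyl)chromen-4-one | COc1ccc(cc1)-c1cc(=O)c2c(O)c(-c3c(O)cc(OC)cc3OC)c(OC(C)C)cc2o1 | intermediate
9 | 6-(2-acetoxy-4,6-dimethoxyphenyl)-5-hydroxy-7-isopropoxy-2-(4-methoxyphenyl)chromen-4-one (not isolated) | COc1ccc(cc1)-c1cc(=O)c2c(O)c(-c3c(OC(C)=O)cc(OC)cc3OC)c(OC(C)C)cc2o1 | intermediate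
10 | 6-(3-acetyl-2-hydroxy-4,6-dimethoxyphenyl)-5-hydroxy-7-isopropoxy-2-(4-methoxyphenyl)chromen-4-one | COc1ccc(cc1)-c1cc(=O)c2c(O)c(-c3c(O)c(C(C)=O)c(OC)cc3OC)c(OC(C)C)cc2o1 | intermediate
11 | 4-methoxybenzaldehyde | COc1ccc(C=O)cc1 | starting material
12 | 5-hydroxy-6-{2-hydroxy-4,6-dimethoxy-3-[(E)-3-(4-methoxyphenyl)prop-2-enoyl]phenyl}-7-isopropoxy-2-(4-methoxyphenyl)chromen-4-one | COc1ccc(cc1)-c1cc(=O)c2c(O)c(-c3c(O)c(C(=O)/C=C/c4ccc(OC)cc4)c(OC)cc3OC)c(OC(C)C)cc2o1 | intermediate
13 | 5-hydroxy-7-isopropoxy-2-(4-methoxyphenyl)-6-[5,7-dimethoxy-2-(4-methoxyphenyl)-4-oxochromen-8-yl]chromen-4-one | COc1ccc(cc1)-c1cc(=O)c2c(O)c(-c3c(OC)cc(OC)c4c(=O)cc(-c5ccc(OC)cc5)oc34)c(OC(C)C)cc2o1 | intermediate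
14 | 5,7-dihydroxy-6-[5-hydroxy-7-methoxy-2-(4-methoxyphenyl)-4-oxochromen-8-yl]-2-(4-methoxyphenyl)chromen-4-one (CNP0146326.0, racemic axis) | COc1ccc(-c2cc(=O)c3c(O)c(-c4c(OC)cc(O)c5c(=O)cc(-c6ccc(OC)cc6)oc45)c(O)cc3o2)cc1 | target

## Step count and least certain steps

Total step count: 9. Longest linear sequence: 9 steps (1 → 14); compounds 4 and 11 enter as purchased materials.

**Step 4 (key step).**
- *What may go wrong.*
  - The phloroglucinol-type ring may capture the trivalent iodine by electrophilic substitution (diaryliodonium salt formation, above all at the carbon between the methoxy groups) instead of giving up an electron.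
  - BF3 bound to the pyranone carbonyl lowers the nucleophilicity of C6. The radical cation then has time for intermolecular coupling or over-oxidation.
  - The Lewis acid may also ionise the acetal.
- *Fallback.* The bridge is kept, but the C–H/C–H oxidation is replaced by a C–I/C–H palladium coupling. It sets out from 2.
  - Iodination with benzyltrimethylammonium dichloroiodate and CaCO3 in CH2Cl2–MeOH goes ortho to the free hydroxyl in 5-hydroxyflavones. It should give 5-hydroxy-6-iodo-7-isopropoxy-2-(4-methoxyphenyl)chromen-4-one F1.
  - Alkylation as in step 2 gives the methylthiomethyl ether F2.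
  - Chlorinolysis as in step 3 gives the chloromethyl ether F3, which is used at once with 4 and Cs2CO3 to give the iodinated mixed acetal F4.
  - Intramolecular direct arylation follows (Pd(OAc)2, PCy3·HBF4, K2CO3, pivalic acid, DMA, 110 °C). Zerovalent palladium inserts into the C6–I bond, and concerted metalation–deprotonation takes place at either equivalent ortho carbon of the phenoxy ring. This closes the same seven-membered ring and returns to the route at 7.

**Step 3.**
- *What may go wrong.* The peri carbonyl may assist ionisation of the chloromethyl ether, followed by hydrolysis or attack of the phenoxide at the pyranone. Ring chlorination may occur if sulfuryl chloride is in excess. The ambident phenoxide may be alkylated at carbon.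
- *Fallback.* The roles of the two partners are reversed. It sets out from 4 and 2.
  - Compound 4 is converted with NaH and ClCH2SMe into 1,3-dimethoxy-5-[(methylsulfanyl)methoxy]benzene F5.
  - SO2Cl2 and cyclohexene at −78 °C turn F5 into 1-(chloromethoxy)-3,5-dimethoxybenzene F6.
  - F6 is added cold, without concentration, to the sodium salt of 2 (NaH, DMF). The route is rejoined at 6.

**Step 5.**
- *What may go wrong.* Solvolysis may be slow because both acetal oxygens are aryl-bound and held in a rigid ring. The freed one-carbon electrophile may be recaptured by the phloroglucinol-type ring.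
- *Fallback.* Chelation-directed Lewis-acid cleavage is used, accepting loss of the isopropyl group. It sets out from 7.
  - BCl3 in CH2Cl2 (−78 → 0 °C, cold aqueous quench) opens the acetal at O5 and removes the isopropyl group. This gives 5,7-dihydroxy-6-(2-hydroxy-4,6-dimethoxyphenyl)-2-(4-methoxyphenyl)chromen-4-one F7.
  - One equivalent of K2CO3 with 2-bromopropane in DMF then re-alkylates the most acidic hydroxyl, the 7-OH. The route is rejoined at 8.

**Step 6.**
- *What may go wrong.* The isopropyl ether may be lost under warm BF3·OEt2/Ac2O. Acylation may occur at the carbon between the methoxy groups or at C8 of unit 1.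
- *Fallback.* A Hoesch reaction replaces the anhydride by a nitrile electrophile at low temperature. It sets out from 8.
  - MeCN, ZnCl2 and HCl gas in Et2O–dioxane at 0 °C give the ketimine F8, collected as its hydrochloride and held ortho to the phenol by hydrogen bonding.
  - Hydrolysis of F8 in hot water returns to the route at 10.

**Step 7.**
- *What may go wrong.* Hydroxide may add at C2 of unit 1 during the long condensation. The pyranone would then open and either cleave by a retro-Claisen path or reclose through O5, which would move the linkage from C6 to C8.
- *Fallback.* Hydroxide is avoided altogether by a Baker–Venkataraman-type acylation. It sets out from 10.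
  - Excess LiHMDS in THF at −78 °C ionises both phenols and the methyl ketone. One equivalent of 4-methoxybenzoyl chloride acylates the enolate to give the β-diketone F9.
  - Cyclodehydration with catalytic H2SO4 in AcOH at 95 °C closes the pyranone. The route is rejoined at 13, bypassing 12 and step 8.

## Further compounds

F1 | step 4 | 5-hydroxy-6-iodo-7-isopropoxy-2-(4-methoxyphenyl)chromen-4-one | COc1ccc(cc1)-c1cc(=O)c2c(O)c(I)c(OC(C)C)cc2o1
F2 | step 4 | 6-iodo-7-isopropoxy-2-(4-methoxyphenyl)-5-[(methylsulfanyl)methoxy]chromen-4-one | COc1ccc(cc1)-c1cc(=O)c2c(OCSC)c(I)c(OC(C)C)cc2o1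
F3 | step 4 | 5-(chloromethoxy)-6-iodo-7-isopropoxy-2-(4-methoxyphenyl)chromen-4-one | COc1ccc(cc1)-c1cc(=O)c2c(OCCl)c(I)c(OC(C)C)cc2o1
F4 | step 4 | 5-[(3,5-dimethoxyphenoxy)methoxy]-6-iodo-7-isopropoxy-2-(4-methoxyphenyl)chromen-4-one | COc1ccc(cc1)-c1cc(=O)c2c(OCOc3cc(OC)cc(OC)c3)c(I)c(OC(C)C)cc2o1
F5 | step 3 | 1,3-dimethoxy-5-[(methylsulfanyl)methoxy]benzene | COc1cc(OCSC)cc(OC)c1
F6 | step 3 | 1-(chloromethoxy)-3,5-dimethoxybenzene | COc1cc(OCCl)cc(OC)c1
F7 | step 5 | 5,7-dihydroxy-6-(2-hydroxy-4,6-dimethoxyphenyl)-2-(4-methoxyphenyl)chromen-4-one | COc1ccc(cc1)-c1cc(=O)c2c(O)c(-c3c(O)cc(OC)cc3OC)c(O)cc2o1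
F8 | step 6 | 5-hydroxy-6-[2-hydroxy-3-(1-iminoethyl)-4,6-dimethoxyphenyl]-7-isopropoxy-2-(4-methoxyphenyl)chromen-4-one | COc1ccc(cc1)-c1cc(=O)c2c(O)c(-c3c(O)c(C(C)=N)c(OC)cc3OC)c(OC(C)C)cc2o1
F9 | step 7 | 1-{2-hydroxy-3-[5-hydroxy-7-isopropoxy-2-(4-methoxyphenyl)-4-oxochromen-6-yl]-4,6-dimethoxyphenyl}-3-(4-methoxyphenyl)propane-1,3-dione | COc1ccc(cc1)-c1cc(=O)c2c(O)c(-c3c(O)c(C(=O)CC(=O)c4ccc(OC)cc4)c(OC)cc3OC)c(OC(C)C)cc2o1
A1 | alternative 1 | 8-(2,4,6-trihydroxyphenyl)-5,7-dimethoxy-2-(4-methoxyphenyl)chromen-4-one | Oc1cc(O)c(-c2c(OC)cc(OC)c3c(=O)cc(-c4ccc(OC)cc4)oc23)c(O)c1
A2 | alternative 1 | methyl 6-[5,7-dimethoxy-2-(4-methoxyphenyl)-4-oxochromen-8-yl]-3,5-dioxohexanoate | COC(=O)CC(=O)CC(=O)Cc1c(OC)cc(OC)c2c(=O)cc(-c3ccc(OC)cc3)oc12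
A3 | alternative 2 | 5,7-diisopropoxy-2-(4-methoxyphenyl)-6-[5,7-dimethoxy-2-(4-methoxyphenyl)-4-oxochromen-8-yl]chromen-4-one | COc1ccc(cc1)-c1cc(=O)c2c(OC(C)C)c(-c3c(OC)cc(OC)c4c(=O)cc(-c5ccc(OC)cc5)oc34)c(OC(C)C)cc2o1
A4 | alternative 2 | 3,3'-diiodo-2',6'-diisopropoxy-4,6-dimethoxybiphenyl-2,4'-diol | Oc1cc(OC(C)C)c(-c2c(O)c(I)c(OC)cc2OC)c(OC(C)C)c1I
A5 | alternative 2 | 4-ethynylanisole | C#Cc1ccc(OC)cc1
A6 | alternative 3 | 7-isopropoxy-5-methoxy-2-(4-methoxyphenyl)-6-[5,7-dimethoxy-2-(4-methoxyphenyl)-4-oxochromen-8-yl]chromen-4-one | COc1c(-c2c(OC)cc(OC)c3c(=O)cc(-c4ccc(OC)cc4)oc23)c(OC(C)C)cc2oc(-c3ccc(OC)cc3)cc(=O)c12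
A7 | alternative 3 | 7-isopropoxy-2-(4-methoxyphenyl)pyrano[4,3-b]pyran-4,5-dione | COc1ccc(cc1)-c1cc(=O)c2c(cc(OC(C)C)oc2=O)o1
A8 | alternative 3 | 5,7-dimethoxy-8-(methoxyethynyl)-2-(4-methoxyphenyl)chromen-4-one | COC#Cc1c(OC)cc(OC)c2c(=O)cc(-c3ccc(OC)cc3)oc12
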